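**Plan**

- Central ring numbering: C1 carries the (S)-3-hydroxybutanoyloxy group, C2 OH, C3 aryl, C4 the 3-phenylpropanoyloxy group, C5 OH, C6 aryl. The enabling feature is that C3(aryl)–C4(O)–C5(O)–C6(aryl) is a 2,3-dioxygenated 1,4-diaryl diene and C1(O)–C2(O) a vicinally dioxygenated two-carbon unit.
- Retrosynthesis: cut the O1–acyl and O4–acyl ester bonds and the benzyl ethers to reach a symmetric 2,5-diaryl-3,6-dihydroxy-1,4-benzoquinone. Then cut ring bonds C6–C1 and C2–C3 to give a 2,5-diaryl-3,4-disiloxycyclopentadienone plus vinylene carbonate. The dienone goes back to a cyclopentanetrione, then to a diaryl acetone and diethyl oxalate, and the diaryl acetone to two molecules of one arylacetic acid.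
- Forward: two molecules of the arylacetic acid are joined to the diaryl acetone, a double Claisen condensation closes a five-membered ring, and O-silylation makes it a diene. Cycloaddition with loss of CO turns it into the six-membered central ring. DDQ aromatizes, and unmasking in air gives the quinone. Two successive O-acylations on its para-related enol oxygens and one hydrogenation finish the synthesis.
- Stereochemistry: the single stereocentre, (S) in the butanoyl chain, is bought as methyl (S)-3-hydroxybutanoate and no bond to it is made or broken. The two cis CH–O centres formed in the cycloaddition are erased on aromatization.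

Key step: step 4

Remark: trione 6 and quinones 13 and 18 are tautomeric systems; each is drawn as one tautomer and reacts through the oxygen atoms shown.

**Route**

Step 1
Reactants: 1 4-(benzyloxy)phenylacetic acid (2 equiv; two molecules are joined)
Product: 3 1,3-bis[4-(benzyloxy)phenyl]propan-2-one, via β-keto acid 2 (not isolated)
Conditions: 1 (2.0 equiv), DCC (1.0 equiv), DMAP (0.25 equiv), CH2Cl2, 25 °C
Reagents that add atoms: 4-(benzyloxy)phenylacetic acid (the second molecule of 1), O=C(O)Cc1ccc(OCc2ccccc2)cc1
Why: DCC/DMAP-mediated decarboxylative Claisen-type self-condensation of an arylacetic acid, in which one activated molecule of 1 acylates the benzylic carbon of a second molecule to give β-keto acid 2, which loses its carboxyl carbon as CO2 to leave the symmetric dibenzyl ketone; the benzyl ethers are inert.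

Step 2
Reactants: 3 1,3-bis[4-(benzyloxy)phenyl]propan-2-one; 4 diethyl oxalate
Product: 6 3,5-bis[4-(benzyloxy)phenyl]cyclopentane-1,2,4-trione (enolized), via open-chain dioxo ester 5 (not isolated)
Conditions: NaOEt (2.5 equiv), EtOH, 0 °C to reflux; then 1 M HCl
Reagents that add atoms: none
Why: Double Claisen condensation (intermolecular, then Dieckmann-type ring closure) of the two benzylic methylene groups with the two ester groups of the oxalate, the classical route from dibenzyl ketones to 3,5-diarylcyclopentane-1,2,4-triones, driven by formation of the sodium enolate of the acidic product.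

Step 3
Reactants: 6 3,5-bis[4-(benzyloxy)phenyl]cyclopentane-1,2,4-trione
Product: 7 2,5-bis[4-(benzyloxy)phenyl]-3,4-bis(tert-butyldimethylsilyloxy)cyclopenta-2,4-dien-1-one
Conditions: TBSOTf (2.3 equiv), Et3N (3 equiv), CH2Cl2, −78 to 0 °C; pentane, filtration, no aqueous work-up
Reagents that add atoms: tert-butyldimethylsilyl trifluoromethanesulfonate, CC(C)(C)[Si](C)(C)OS(=O)(=O)C(F)(F)F
Why: Twofold silyl enol ether formation on a strongly acidic enolized trione, one silyl group from each of two molecules of the triflate; silyl transfer between the ring oxygens is reversible under these conditions, so the symmetric cross-conjugated isomer with both silyloxy donors β to the ring carbonyl is the expected product, and its aryl and bulky silyl groups should keep it monomeric.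

Step 4
Reactants: 7 2,5-bis[4-(benzyloxy)phenyl]-3,4-bis(tert-butyldimethylsilyloxy)cyclopenta-2,4-dien-1-one; 8 vinylene carbonate
Product: 10 cis-4,7-bis[4-(benzyloxy)phenyl]-5,6-bis(tert-butyldimethylsilyloxy)-3a,7a-dihydro-1,3-benzodioxol-2-one (meso), via endo 7-oxonorbornene carbonate 9 (not isolated)
Conditions: 8 (10 equiv, neat), BHT (2 mol %), 2,6-di-tert-butylpyridine (5 mol %), sealed tube, argon, 150 °C; excess 8 removed in vacuo
Reagents that add atoms: none
Why: The alkene of 8 adds in a thermal Diels–Alder reaction across C2 and C5 of the cyclopentadienone (the two aryl-bearing carbons) to give the 7-oxonorbornene 9, which at the same temperature loses carbon monoxide by cheletropic extrusion to leave the cyclohexa-1,3-diene 10; the closest known reaction type is the addition of maleic anhydride or vinylene carbonate to tetraarylcyclopentadienones with loss of CO. The six-membered ring is closed by the concerted suprafacial [4+2] addition itself, which forms C6–C1 and C2–C3 of the central ring, and the former ring carbonyl leaves as the one-carbon bridge. The two new sp3 centres are cis because the Z geometry of 8 is carried through the suprafacial addition; the product is meso and both centres vanish in step 5, so endo or exo approach does not matter. Both partners are symmetric, so there is no regiochemical question. The selectivity needed is chemoselectivity against heterolysis of the allylic carbonate C–O bond in 10 (aromatization with loss of one oxygen) and against radical polymerization of 8; an acid-free medium buffered by a hindered pyridine, the lowest temperature at which CO is lost, and BHT should secure it.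

Step 5
Reactants: 10 cis-4,7-bis[4-(benzyloxy)phenyl]-5,6-bis(tert-butyldimethylsilyloxy)-3a,7a-dihydro-1,3-benzodioxol-2-one
Product: 11 4,7-bis[4-(benzyloxy)phenyl]-5,6-bis(tert-butyldimethylsilyloxy)-1,3-benzodioxol-2-one
Conditions: DDQ (1.1 equiv), toluene, 0 to 25 °C; filtration
Reagents that add atoms: none
Why: DDQ dehydrogenation of a cyclohexa-1,3-diene to the arene, in which hydride abstraction from an allylic CH–O carbon gives a cation stabilized by the silyloxy and 4-alkoxyphenyl groups and loss of the neighbouring proton aromatizes the ring with both carbonate oxygens retained; no base is present.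

Step 6
Reactants: 11 4,7-bis[4-(benzyloxy)phenyl]-5,6-bis(tert-butyldimethylsilyloxy)-1,3-benzodioxol-2-one
Product: 13 2,5-bis[4-(benzyloxy)phenyl]-3,6-dihydroxy-1,4-benzoquinone, via tetrol 12 (not isolated)
Conditions: K2CO3 (5 equiv), MeOH–THF (3:1), 25 °C, open to air; then 1 M HCl
Reagents that add atoms: none
Why: Base-mediated methanolysis of the cyclic aryl carbonate and of both aryl silyl ethers frees tetrol 12, whose anion is oxidized by air (hydroquinone autoxidation) to the dihydroxyquinone, a fully substituted quinone with no site for conjugate addition.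

Step 7
Reactants: 14 methyl (S)-3-hydroxybutanoate
Product: 15 methyl (S)-3-(benzyloxy)butanoate
Conditions: benzyl 2,2,2-trichloroacetimidate (1.3 equiv), TfOH (5 mol %), CH2Cl2–cyclohexane (1:2), 0 to 25 °C
Reagents that add atoms: benzyl 2,2,2-trichloroacetimidate, ClC(Cl)(Cl)C(=N)OCc1ccccc1
Why: Acid-catalysed O-benzylation with a trichloroacetimidate avoids the base that would cause β-elimination to the crotonate, and the C–O bond at the stereocentre is not broken, so (S) is retained.

Step 8
Reactants: 15 methyl (S)-3-(benzyloxy)butanoate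
Product: 16 (S)-3-(benzyloxy)butanoic acid
Conditions: LiOH·H2O (1.5 equiv), THF–H2O (3:1), 0 °C; then 1 M HCl to pH 2
Reagents that add atoms: lithium hydroxide, [Li+].[OH-]
Why: Saponification of a methyl ester by acyl–oxygen cleavage at 0 °C is faster than E1cB loss of benzyloxide, and the stereocentre is β to the carbonyl and cannot epimerize.

Step 9
Reactants: 13 2,5-bis[4-(benzyloxy)phenyl]-3,6-dihydroxy-1,4-benzoquinone; 17 3-phenylpropanoyl chloride
Product: 18 2,5-bis[4-(benzyloxy)phenyl]-4-hydroxy-3,6-dioxocyclohexa-1,4-dien-1-yl 3-phenylpropanoate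
Conditions: iPr2NEt (2.1 equiv), THF–CH2Cl2, −40 °C; 17 (1.0 equiv) added slowly, −40 to 0 °C; 0.5 M HCl wash
Reagents that add atoms: none
Why: O-acylation of a hydroxyquinone (a vinylogous carboxylate) with an acid chloride; the dianion of 13 is a stronger nucleophile than the monoanion of the monoester, so one equivalent of 17 should stop largely at 18, and the two hydroxyls of 13 are equivalent, so only one monoester can form.

Step 10
Reactants: 18 2,5-bis[4-(benzyloxy)phenyl]-4-hydroxy-3,6-dioxocyclohexa-1,4-dien-1-yl 3-phenylpropanoate; 16 (S)-3-(benzyloxy)butanoic acid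
Product: 20 2,5-bis[4-(benzyloxy)phenyl]-3,6-dioxo-4-[(3-phenylpropanoyl)oxy]cyclohexa-1,4-dien-1-yl (S)-3-(benzyloxy)butanoate, via acid chloride 19 (not isolated)
Conditions: 16, (COCl)2 (1.2 equiv), DMF (cat.), CH2Cl2, 0 to 25 °C, evaporate; then 18, 2,6-lutidine (1.1 equiv), CH2Cl2, −20 to 0 °C
Reagents that add atoms: oxalyl chloride, ClC(=O)C(=O)Cl (supplies only the chlorine of 19)
Why: Acid chloride formation followed by O-acylation of the remaining hydroxyquinone oxygen, which for 2,5-dihydroxy-1,4-benzoquinones gives the 2,5-diacyloxy-1,4-quinone; the hindered base and low temperature should prevent ketene formation, loss of benzyl alcohol and acyl exchange between the two esters, and the stereocentre is untouched.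

Step 11
Reactants: 20 2,5-bis[4-(benzyloxy)phenyl]-3,6-dioxo-4-[(3-phenylpropanoyl)oxy]cyclohexa-1,4-dien-1-yl (S)-3-(benzyloxy)butanoate
Product: 22 2,5-dihydroxy-3,6-bis(4-hydroxyphenyl)-4-[(3-phenylpropanoyl)oxy]phenyl (S)-3-hydroxybutanoate (the target), via hydroquinone tribenzyl ether 21 (not isolated)
Conditions: H2 (1 atm), 10% Pd/C, EtOAc–AcOH (100:1), 25 °C; filtration; chromatography on acid-washed silica
Reagents that add atoms: none
Why: Catalytic hydrogenation reduces the quinone to hydroquinone 21 at once and then hydrogenolyses the two aryl benzyl ethers and the secondary benzyl ether; the acyl groups sit on para-related oxygens because they were placed on the two enol oxygens of the quinone, and the neutral to slightly acidic aprotic medium should prevent acyl migration to the neighbouring phenols.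

**Compound list**

1 | 4-(benzyloxy)phenylacetic acid | O=C(O)Cc1ccc(OCc2ccccc2)cc1 | starting material
2 | 2,4-bis[4-(benzyloxy)phenyl]-3-oxobutanoic acid (racemic) | O=C(O)C(c1ccc(OCc2ccccc2)cc1)C(=O)Cc1ccc(OCc2ccccc2)cc1 | intermediate (not isolated)
3 | 1,3-bis[4-(benzyloxy)phenyl]propan-2-one | O=C(Cc1ccc(OCc2ccccc2)cc1)Cc1ccc(OCc2ccccc2)cc1 | intermediate
4 | diethyl oxalate | CCOC(=O)C(=O)OCC | starting material
5 | ethyl 3,5-bis[4-(benzyloxy)phenyl]-2,4-dioxopentanoate (racemic, enolizable) | CCOC(=O)C(=O)C(c1ccc(OCc2ccccc2)cc1)C(=O)Cc1ccc(OCc2ccccc2)cc1 | intermediate (not isolated)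
6 | 3,5-bis[4-(benzyloxy)phenyl]cyclopentane-1,2,4-trione, drawn as its dienediol tautomer 2,5-bis[4-(benzyloxy)phenyl]-3,4-dihydroxycyclopenta-2,4-dien-1-one | O=C1C(c2ccc(OCc3ccccc3)cc2)=C(O)C(O)=C1c1ccc(OCc2ccccc2)cc1 | intermediate
7 | 2,5-bis[4-(benzyloxy)phenyl]-3,4-bis(tert-butyldimethylsilyloxy)cyclopenta-2,4-dien-1-one | O=C1C(c2ccc(OCc3ccccc3)cc2)=C(O[Si](C)(C)C(C)(C)C)C(O[Si](C)(C)C(C)(C)C)=C1c1ccc(OCc2ccccc2)cc1 | intermediate
8 | vinylene carbonate (1,3-dioxol-2-one) | O=C1OC=CO1 | starting material
9 | 4,7-bis[4-(benzyloxy)phenyl]-5,6-bis(tert-butyldimethylsilyloxy)-3a,4,7,7a-tetrahydro-4,7-methano-1,3-benzodioxole-2,8-dione, carbonate oxygens endo (meso) | O=C1O[C@H]2[C@@H](O1)[C@@]3(c4ccc(OCc5ccccc5)cc4)C(O[Si](C)(C)C(C)(C)C)=C(O[Si](C)(C)C(C)(C)C)[C@]2(c4ccc(OCc5ccccc5)cc4)C3=O | intermediate (not isolated)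
10 | cis-4,7-bis[4-(benzyloxy)phenyl]-5,6-bis(tert-butyldimethylsilyloxy)-3a,7a-dihydro-1,3-benzodioxol-2-one (meso) | O=C1O[C@H]2[C@@H](O1)C(c1ccc(OCc3ccccc3)cc1)=C(O[Si](C)(C)C(C)(C)C)C(O[Si](C)(C)C(C)(C)C)=C2c1ccc(OCc2ccccc2)cc1 | intermediate
11 | 4,7-bis[4-(benzyloxy)phenyl]-5,6-bis(tert-butyldimethylsilyloxy)-1,3-benzodioxol-2-one | O=C1Oc2c(O1)c(-c1ccc(OCc3ccccc3)cc1)c(O[Si](C)(C)C(C)(C)C)c(O[Si](C)(C)C(C)(C)C)c2-c1ccc(OCc2ccccc2)cc1 | intermediate
12 | 3,6-bis[4-(benzyloxy)phenyl]benzene-1,2,4,5-tetrol | Oc1c(O)c(-c2ccc(OCc3ccccc3)cc2)c(O)c(O)c1-c1ccc(OCc2ccccc2)cc1 | intermediate (not isolated)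
13 | 2,5-bis[4-(benzyloxy)phenyl]-3,6-dihydroxy-1,4-benzoquinone | O=C1C(O)=C(c2ccc(OCc3ccccc3)cc2)C(=O)C(O)=C1c1ccc(OCc2ccccc2)cc1 | intermediate
14 | methyl (S)-3-hydroxybutanoate | C[C@H](O)CC(=O)OC | starting material
15 | methyl (S)-3-(benzyloxy)butanoate | C[C@H](OCc1ccccc1)CC(=O)OC | intermediate
16 | (S)-3-(benzyloxy)butanoic acid | C[C@H](OCc1ccccc1)CC(=O)O | intermediate
17 | 3-phenylpropanoyl chloride | O=C(Cl)CCc1ccccc1 | starting material
18 | 2,5-bis[4-(benzyloxy)phenyl]-4-hydroxy-3,6-dioxocyclohexa-1,4-dien-1-yl 3-phenylpropanoate | O=C1C(OC(=O)CCc2ccccc2)=C(c2ccc(OCc3ccccc3)cc2)C(=O)C(O)=C1c1ccc(OCc2ccccc2)cc1 | intermediate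
19 | (S)-3-(benzyloxy)butanoyl chloride | C[C@H](OCc1ccccc1)CC(=O)Cl | intermediate (not isolated)
20 | 2,5-bis[4-(benzyloxy)phenyl]-3,6-dioxo-4-[(3-phenylpropanoyl)oxy]cyclohexa-1,4-dien-1-yl (S)-3-(benzyloxy)butanoate | O=C1C(OC(=O)CCc2ccccc2)=C(c2ccc(OCc3ccccc3)cc2)C(=O)C(OC(=O)C[C@H](C)OCc2ccccc2)=C1c1ccc(OCc2ccccc2)cc1 | intermediate
21 | 3,6-bis[4-(benzyloxy)phenyl]-2,5-dihydroxy-4-[(3-phenylpropanoyl)oxy]phenyl (S)-3-(benzyloxy)butanoate | Oc1c(OC(=O)CCc2ccccc2)c(-c2ccc(OCc3ccccc3)cc2)c(O)c(OC(=O)C[C@H](C)OCc2ccccc2)c1-c1ccc(OCc2ccccc2)cc1 | intermediate (not isolated)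
22 | 2,5-dihydroxy-3,6-bis(4-hydroxyphenyl)-4-[(3-phenylpropanoyl)oxy]phenyl (S)-3-hydroxybutanoate | C[C@H](O)CC(=O)Oc1c(O)c(-c2ccc(O)cc2)c(OC(=O)CCc2ccccc2)c(O)c1-c1ccc(O)cc1 | target

**Step count**

Total: 11 steps. Longest linear sequence: 9 steps (steps 1–6 and 9–11, from 1 to 22); steps 7 and 8 make the side-chain acid.

**Steps most likely to fail**

Step 4. The cycloaddition may be slow at the temperature the adduct tolerates, so that radical polymerization of the dienophile and heterolysis of the allylic carbonate C–O bond of the product (followed by aromatization with loss of one oxygen) overtake product formation. The fallback sets out from dienone 7 and changes the two-carbon partner to an alkyne whose substituents are turned into oxygen afterwards. Heating 7 with purchased 1,2-bis(4,4,5,5-tetramethyl-1,3,2-dioxaborolan-2-yl)ethyne in mesitylene at 160–180 °C should give the norbornadienone F1, which loses CO spontaneously to the hexasubstituted benzene-1,2-diboronate F2 (Diels–Alder reaction of a cyclopentadienone with an alkynylboronate). No sp3 C–O bond exists at any stage, so the mixture can be heated as long as needed. Oxidation of both C–B bonds with H2O2 (2 equiv) and aqueous NaOH in THF–MeOH, a medium that also cleaves the aryl silyl ethers, should lead to tetrol 12. Admission of air then gives quinone 13, where the route is rejoined.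

Step 3. Silyl transfer among the three ring oxygens may leave part of the material as the unsymmetrical 2,4-disiloxy dienone, a diene with oxygen on one terminus that would add 8 across the wrong carbons. The vinylogous silyl esters may also hydrolyse on handling. The fallback sets out from trione 6 and ties the two adjacent oxygens together with one silicon atom. tBu2Si(OTf)2 and 2,6-lutidine in CH2Cl2 should give the di-tert-butylsilylene dienone F3. A silylene can bridge only the two neighbouring oxygens, because 1,3-related oxygens on the five-membered ring are too far apart, so the 3,4-dioxygenated diene is enforced. F3 is then carried through the conditions of steps 4 to 6. With 8 at 150 °C it should give the bridged ketone F4 and, after loss of CO, the diene carbonate F5. DDQ should give the arene F6. K2CO3 in MeOH under air should cleave carbonate and silylene to tetrol 12 and give quinone 13, where the route is rejoined.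

Step 9. Discrimination between the first and the second acylation may be poor, giving the symmetric diester alongside unchanged 13. The fallback sets out from 13 and reverses the direction of the selection. Excess 17 with pyridine in CH2Cl2 should give the symmetric bis(3-phenylpropanoate) F7. One acyl group is then removed with NaOMe (1.0 equiv) in MeOH–THF at −40 °C. After the first cleavage the product is an anion whose remaining ester is deactivated toward a second attack, so the reaction should stop at monoester 18, where the route is rejoined.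

**Further compounds**

F1 | step 4 | 1,4-bis[4-(benzyloxy)phenyl]-5,6-bis(tert-butyldimethylsilyloxy)-2,3-bis(4,4,5,5-tetramethyl-1,3,2-dioxaborolan-2-yl)bicyclo[2.2.1]hepta-2,5-dien-7-one (meso) | O=C1[C@@]2(c3ccc(OCc4ccccc4)cc3)C(B3OC(C)(C)C(C)(C)O3)=C(B3OC(C)(C)C(C)(C)O3)[C@]1(c3ccc(OCc4ccccc4)cc3)C(O[Si](C)(C)C(C)(C)C)=C2O[Si](C)(C)C(C)(C)C
F2 | step 4 | 2,2'-{3,6-bis[4-(benzyloxy)phenyl]-4,5-bis(tert-butyldimethylsilyloxy)-1,2-phenylene}bis(4,4,5,5-tetramethyl-1,3,2-dioxaborolane) | CC1(C)OB(OC1(C)C)c1c(B2OC(C)(C)C(C)(C)O2)c(-c2ccc(OCc3ccccc3)cc2)c(O[Si](C)(C)C(C)(C)C)c(O[Si](C)(C)C(C)(C)C)c1-c1ccc(OCc2ccccc2)cc1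
F3 | step 3 | 4,6-bis[4-(benzyloxy)phenyl]-2,2-di-tert-butyl-5H-cyclopenta[d][1,3,2]dioxasilol-5-one | O=C1C(c3ccc(OCc4ccccc4)cc3)=C2O[Si](C(C)(C)C)(C(C)(C)C)OC2=C1c1ccc(OCc2ccccc2)cc1
F4 | step 3 | endo adduct of F3 and 8: 7-oxonorbornene cis-carbonate with the enediol bridged by di-tert-butylsilylene (meso) | O=C1O[C@H]2[C@@H](O1)[C@@]3(c5ccc(OCc6ccccc6)cc5)C4=C(O[Si](C(C)(C)C)(C(C)(C)C)O4)[C@]2(c5ccc(OCc6ccccc6)cc5)C3=O
F5 | step 3 | cis-4,7-bis[4-(benzyloxy)phenyl]-5,6-(di-tert-butylsilylenedioxy)-3a,7a-dihydro-1,3-benzodioxol-2-one (meso) | O=C1O[C@H]2[C@@H](O1)C(c1ccc(OCc4ccccc4)cc1)=C3O[Si](C(C)(C)C)(C(C)(C)C)OC3=C2c1ccc(OCc2ccccc2)cc1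
F6 | step 3 | 4,7-bis[4-(benzyloxy)phenyl]-5,6-(di-tert-butylsilylenedioxy)-1,3-benzodioxol-2-one | O=C1Oc2c(O1)c(-c1ccc(OCc4ccccc4)cc1)c3O[Si](C(C)(C)C)(C(C)(C)C)Oc3c2-c1ccc(OCc2ccccc2)cc1
F7 | step 9 | 2,5-bis[4-(benzyloxy)phenyl]-3,6-dioxocyclohexa-1,4-diene-1,4-diyl bis(3-phenylpropanoate) | O=C1C(OC(=O)CCc2ccccc2)=C(c2ccc(OCc3ccccc3)cc2)C(=O)C(OC(=O)CCc2ccccc2)=C1c1ccc(OCc2ccccc2)cc1
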